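**Strategy.** Magnone B is disconnected at the two exocyclic C–C bonds of its oxolane (O1, C2–C5). The hydroxymethyl carbon on C3 and the ketone carbon on C4 sit on the same face, so both are traced to the two alkene carbons of a cyclobutene cis-fused across C3–C4. One cobalt-catalysed (2+2) cycloaddition of a terminal arylalkyne to the C3=C4 bond of an enantioenriched 2-aryl-2,5-dihydrofuran forms both bonds, the four-membered ring and the C3/C4 stereocentres, anti to the C2 aryl group. The dihydrofuran comes from an asymmetric Heck arylation; ozonolysis and aldehyde-selective reduction then unveil the cis keto alcohol.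

Key step: step 3

Assumption: the (R)-antipode of the tert-butyl phosphinooxazoline ligand is taken to deliver the (S)-dihydrofuran, as expected for aryl triflates with this ligand class; the configuration is to be confirmed before the cycloaddition and the ligand antipode exchanged if needed.

Step 1
Reactants: 1 3,4,5-trimethoxyphenol
Product: 2 3,4,5-trimethoxyphenyl trifluoromethanesulfonate
Conditions: Tf2O, pyridine, CH2Cl2, 0 °C to rt
Reagents that add atoms: trifluoromethanesulfonic anhydride (Tf2O), O=S(=O)(OS(=O)(=O)C(F)(F)F)C(F)(F)F
Why: O-sulfonylation of the phenol by the anhydride with pyridine as acid scavenger is a standard aryl triflate synthesis and creates no stereocenter.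

Step 2
Reactants: 2 3,4,5-trimethoxyphenyl trifluoromethanesulfonate; 3 2,3-dihydrofuran (excess)
Product: 4 (S)-2-(3,4,5-trimethoxyphenyl)-2,5-dihydrofuran
Conditions: Pd2(dba)3 (1.5 mol %), (R)-4-tert-butyl-2-[2-(diphenylphosphanyl)phenyl]-4,5-dihydrooxazole (6 mol %), i-Pr2NEt, THF, 70 °C
Reagents that add atoms: none
Why: Asymmetric Mizoroki–Heck reaction by the cationic pathway, in which the triflate adds oxidatively to zerovalent palladium, the aryl group is transferred to the oxygen-bearing alkene carbon, β-hydride elimination occurs toward C3 and the P,N-ligated hydride releases the alkene without re-insertion, so the 2,5-dihydro isomer should result; the C2 stereocenter is set by ligand-controlled choice of the alkene face in the insertion.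

Step 3
Reactants: 4 (S)-2-(3,4,5-trimethoxyphenyl)-2,5-dihydrofuran; 5 4-ethynyl-1,2-dimethoxybenzene (1.5 equiv)
Product: 6 (1S,2S,5S)-6-(3,4-dimethoxyphenyl)-2-(3,4,5-trimethoxyphenyl)-3-oxabicyclo[3.2.0]hept-6-ene (cis-fused, cyclobutene anti to the 2-aryl group)
Conditions: CoBr2(dppp) (10 mol %), Zn powder (50 mol %), NaB[3,5-(CF3)2C6H3]4 (15 mol %), CH2Cl2, rt, 5 added slowly over several hours
Reagents that add atoms: none
Why: Zinc reduces the divalent cobalt precatalyst and the borate salt removes bromide; the cationic monovalent cobalt–dppp fragment then binds 5 and the C3=C4 bond of 4 on the face away from the aryl group, oxidative cyclization forms the C3–CH bond and a trivalent cobaltacyclopentene with cobalt on C4 and on the aryl-bearing carbon, and C–C reductive elimination forms the C4–C(aryl) bond and frees the catalyst. The closest known reaction type is the cationic cobalt–bisphosphine (2+2) cycloaddition of alkynes with cycloalkenes such as cyclopentene, where the ring C–H bonds of the metallacycle cannot align for β-hydride elimination, so cyclobutenes and not ene-type dienes are formed. The cyclobutene is closed by ring-contracting reductive elimination from the five-membered metallacycle, suprafacially on the alkene, which makes the four/five ring fusion cis by necessity. The two new stereocenters (C3 and C4 of the oxolane, C1 and C5 of the bicycle) are set relative to C2 by substrate control, the catalyst approaching anti to the aryl substituent. The step needs regioselectivity, face selectivity and chemoselectivity over alkyne cyclotrimerization: the first is expected because an arylalkyne places its aryl-bearing carbon next to cobalt and the bulky ligated cobalt prefers C4, the alkene carbon remote from the C2 aryl group; the second follows from that same aryl group; the third from keeping the alkyne concentration low.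

Step 4
Reactants: 6 (1S,2S,5S)-6-(3,4-dimethoxyphenyl)-2-(3,4,5-trimethoxyphenyl)-3-oxabicyclo[3.2.0]hept-6-ene
Product: 8 (2S,3S,4R)-4-(3,4-dimethoxybenzoyl)-2-(3,4,5-trimethoxyphenyl)oxolane-3-carbaldehyde, via secondary ozonide 7 (not isolated)
Conditions: O3, CH2Cl2, −78 °C (Sudan red 7B as end-point indicator); then PPh3, −78 °C to rt; crude product used at once
Reagents that add atoms: ozone, [O-][O+]=O
Why: Ozonolysis by the Criegee sequence (cycloaddition, cycloreversion, recombination to the ozonide) followed by phosphine reduction should cleave only the strained styrene-type double bond, which reacts far faster than the methoxyarenes, and no bond to C2, C3 or C4 is broken in a cold, neutral medium.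

Step 5
Reactants: 8 (2S,3S,4R)-4-(3,4-dimethoxybenzoyl)-2-(3,4,5-trimethoxyphenyl)oxolane-3-carbaldehyde
Product: 9 magnone B, (3,4-dimethoxyphenyl)[(3R,4R,5S)-4-(hydroxymethyl)-5-(3,4,5-trimethoxyphenyl)oxolan-3-yl]methanone
Conditions: NaBH(OAc)3 (2 equiv), CH2Cl2, 0 °C to rt
Reagents that add atoms: none
Why: Chemoselective carbonyl reduction by a weak, non-basic acyloxyborohydride, which reduces aldehydes but not aryl ketones, so the formyl group on C3 should become the hydroxymethyl group while the electron-rich aryl ketone and the epimerizable C3 and C4 centers stay as they are.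

**Compound list**

1 | 3,4,5-trimethoxyphenol | COc1cc(O)cc(OC)c1OC | starting material
2 | 3,4,5-trimethoxyphenyl trifluoromethanesulfonate | COc1cc(OS(=O)(=O)C(F)(F)F)cc(OC)c1OC | intermediate
3 | 2,3-dihydrofuran | C1=COCC1 | starting material
4 | (S)-2-(3,4,5-trimethoxyphenyl)-2,5-dihydrofuran | COc1cc([C@@H]2C=CCO2)cc(OC)c1OC | intermediate
5 | 4-ethynyl-1,2-dimethoxybenzene | COc1ccc(C#C)cc1OC | starting material
6 | (1S,2S,5S)-6-(3,4-dimethoxyphenyl)-2-(3,4,5-trimethoxyphenyl)-3-oxabicyclo[3.2.0]hept-6-ene | COc1ccc(C3=C[C@@H]4[C@@H](c5cc(OC)c(OC)c(OC)c5)OC[C@H]34)cc1OC | intermediate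
7 | secondary ozonide of 6: the two former alkene carbons are joined by an –O– bridge and an –O–O– bridge (1,2,4-trioxolane fused to the oxolane at C3 and C4); mixture of exo and endo isomers, acetal carbons unassigned | COc1ccc(C23OOC(O2)[C@@H]2[C@@H](c4cc(OC)c(OC)c(OC)c4)OC[C@H]32)cc1OC | intermediate (not isolated)
8 | (2S,3S,4R)-4-(3,4-dimethoxybenzoyl)-2-(3,4,5-trimethoxyphenyl)oxolane-3-carbaldehyde | COc1ccc(C(=O)[C@H]2CO[C@H](c3cc(OC)c(OC)c(OC)c3)[C@H]2C=O)cc1OC | intermediate
9 | magnone B, (3,4-dimethoxyphenyl)[(3R,4R,5S)-4-(hydroxymethyl)-5-(3,4,5-trimethoxyphenyl)oxolan-3-yl]methanone | COc1ccc(C(=O)[C@H]2CO[C@H](c3cc(OC)c(OC)c(OC)c3)[C@H]2CO)cc1OC | target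

**Step count and risks**

Total step count: 5. Longest linear sequence: 5 steps (1 → 2 → 4 → 6 → 8 → 9).

Steps most likely to fail:

Step 3. Regiocontrol in the oxidative cyclization may erode, so that the aryl-bearing alkyne carbon also bonds to C3, and the terminal alkyne may be consumed by cyclotrimerization. Ligand variation, including a chiral bisphosphine matched to 4 to add catalyst control over the choice between C3 and C4, is only a change of conditions. The change of approach sets out from dihydrofuran 4 and builds the four-membered ring by ketene chemistry. Dichloroketene (Cl3CCOCl, Zn(Cu), Et2O/DME) should add to the alkene face anti to the aryl group in a polar, asynchronous cycloaddition whose carbonyl carbon leads and is expected at the less encumbered C4. This gives cis-fused (2S)-7,7-dichloro-2-(3,4,5-trimethoxyphenyl)-3-oxabicyclo[3.2.0]heptan-6-one F1; a regioisomer, if formed, would be removed at this ketone stage. Zn in AcOH removes the chlorines to give (2S)-2-(3,4,5-trimethoxyphenyl)-3-oxabicyclo[3.2.0]heptan-6-one F2. The arylcerium reagent from 4-bromo-1,2-dimethoxybenzene (n-BuLi, then CeCl3, THF, −78 °C) adds to the ketone to give 6-(3,4-dimethoxyphenyl)-2-(3,4,5-trimethoxyphenyl)-3-oxabicyclo[3.2.0]heptan-6-ol F3. Dehydration with the Burgess reagent toward the ring CH2 group comes back to the route at cyclobutene 6.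

Step 4. Ozone may over-oxidize the two electron-rich arenes, or the cis keto aldehyde may epimerize at C3 or C4 while the peroxide is reduced. The fallback sets out from cyclobutene 6 and avoids ozone. Dihydroxylation (OsO4 cat., N-methylmorpholine N-oxide, acetone/H2O) on the convex face should give exo-cis 6-(3,4-dimethoxyphenyl)-2-(3,4,5-trimethoxyphenyl)-3-oxabicyclo[3.2.0]heptane-6,7-diol F4. Glycol cleavage with NaIO4 on silica gel in CH2Cl2 (or Pb(OAc)4, CH2Cl2, 0 °C) comes back to the route at keto aldehyde 8 under neutral conditions.

Step 5. Discrimination between aldehyde and ketone may be incomplete, or the reduction may be slow enough for the keto aldehyde to epimerize. The fallback sets out from keto aldehyde 8 and reduces both carbonyl groups on purpose with neutral Zn(BH4)2 (Et2O, −20 to 0 °C). This gives (3,4-dimethoxyphenyl)[(3R,4R,5S)-4-(hydroxymethyl)-5-(3,4,5-trimethoxyphenyl)oxolan-3-yl]methanol F5 as a mixture of carbinol epimers. Activated MnO2 (CH2Cl2, rt) should then re-oxidize only the benzylic secondary alcohol and leave the primary alcohol, coming back to the route at magnone B 9.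

**Further compounds**

F1 | step 3 | (2S)-7,7-dichloro-2-(3,4,5-trimethoxyphenyl)-3-oxabicyclo[3.2.0]heptan-6-one, cis-fused, four-membered ring anti to the aryl group | O=C3C(Cl)(Cl)[C@@H]4[C@@H](c5cc(OC)c(OC)c(OC)c5)OC[C@H]34
F2 | step 3 | (2S)-2-(3,4,5-trimethoxyphenyl)-3-oxabicyclo[3.2.0]heptan-6-one, cis-fused, four-membered ring anti to the aryl group | O=C3C[C@@H]4[C@@H](c5cc(OC)c(OC)c(OC)c5)OC[C@H]34
F3 | step 3 | 6-(3,4-dimethoxyphenyl)-2-(3,4,5-trimethoxyphenyl)-3-oxabicyclo[3.2.0]heptan-6-ol, ring stereocenters as in 6, carbinol configuration immaterial | COc1ccc(C3(O)C[C@@H]4[C@@H](c5cc(OC)c(OC)c(OC)c5)OC[C@H]34)cc1OC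
F4 | step 4 | exo-cis 6-(3,4-dimethoxyphenyl)-2-(3,4,5-trimethoxyphenyl)-3-oxabicyclo[3.2.0]heptane-6,7-diol, ring stereocenters as in 6 | COc1ccc([C@]3(O)[C@@H](O)[C@@H]4[C@@H](c5cc(OC)c(OC)c(OC)c5)OC[C@H]34)cc1OC
F5 | step 5 | (3,4-dimethoxyphenyl)[(3R,4R,5S)-4-(hydroxymethyl)-5-(3,4,5-trimethoxyphenyl)oxolan-3-yl]methanol, both carbinol epimers | COc1ccc(C(O)[C@H]2CO[C@H](c3cc(OC)c(OC)c(OC)c3)[C@H]2CO)cc1OC
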